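**Plan**

1. Cuts (flavanone numbering; ring A = benzo ring, ring B = 2-aryl ring, ring C = pyranone): the four O–MOM bonds, then C4–C4a of ring C, then O1–C2, then the C6–CH2 bond of the farnesyl chain and the C8a–O bond; in the ring B piece, C3–C4.
2. Enabling feature: ring A is a 2-farnesylphloroglucinol whose O1 sits para to the chain carbon, on the local twofold axis through C6 and C8a. C4a and C8 are therefore equivalent, so C-acylation ortho to O1 can only give the 6-farnesyl isomer, whereas O-cyclization of a chalcone would have to choose between two different hydroxyls.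
3. Forward, ring A phenol: resorcinol → bis-MOM ether → C2 farnesylation by ortho-lithiation → para C–H borylation/oxidation → ortho-iodination. Ring B piece: methyl 3,5-dihydroxybenzoate → β-keto Weinreb amide → (R)-carbinol.
4. The halves are joined at O1–C2 by Mitsunobu etherification. Ring C, the last ring, is closed at C4–C4a by iodine–lithium exchange and anionic cycloacylation of the Weinreb amide; acid then removes the MOM groups.
5. Stereochemistry: C2 (S) comes from asymmetric transfer hydrogenation (R alcohol) followed by SN2 inversion in the Mitsunobu step; the E,E chain geometry comes from (2E,6E)-farnesyl bromide.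

Key step: step 9

Remark: farnesyl means (2E,6E)-3,7,11-trimethyldodeca-2,6,10-trien-1-yl and MOM means methoxymethyl throughout; the sense of induction in step 7 is taken from the aryl ketone model of the catalyst, and the (S,S) catalyst would be used if the opposite carbinol formed.

**Route**

Step 1
Reactants: 1 resorcinol
Product: 2 1,3-bis(methoxymethoxy)benzene
Conditions: NaH, MOMCl, DMF, 0 °C to rt
Reagents that add atoms: chloromethyl methyl ether (MOMCl), COCCl
Why: Williamson ether synthesis on the bis-phenoxide; MOM is chosen because it directs the ortho-lithiation of step 2, survives organolithium reagents and falls to mild acid at the end.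

Step 2
Reactants: 2 1,3-bis(methoxymethoxy)benzene; 3 (2E,6E)-farnesyl bromide
Product: 4 2-farnesyl-1,3-bis(methoxymethoxy)benzene
Conditions: n-BuLi, THF, 0 °C to rt; CuBr·SMe2 (10 mol%), then 3, −78 to 0 °C
Reagents that add atoms: none
Why: Directed ortho-metalation at C2, the position flanked by both OMOM groups, then copper-catalysed SN2 allylation of the aryl anion at the primary carbon of the allylic bromide, which leaves the chain E,E.

Step 3
Reactants: 4 2-farnesyl-1,3-bis(methoxymethoxy)benzene
Product: 6 3,5-bis(methoxymethoxy)-4-farnesylphenol, via arylboronate 5 (not isolated)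
Conditions: [Ir(OMe)(cod)]2 (1.5 mol%), 4,4'-di-tert-butyl-2,2'-bipyridine (3 mol%), B2pin2 (1.0 equiv), THF, 60 °C; then aq. NaOH, 30% H2O2, 0 °C
Reagents that add atoms: hydrogen peroxide, OO (the phenol oxygen); bis(pinacolato)diboron, CC1(C)OB(OC1(C)C)B1OC(C)(C)C(C)(C)O1 (the boron group of 5)
Why: Iridium-catalysed aromatic C–H borylation is sterically governed and should take the only ring C–H with no ortho substituent (para to the chain, on the symmetry axis), the hindered trisubstituted alkenes being poor substrates for the catalyst; oxidation of the C–B bond by alkaline hydrogen peroxide (boronate 1,2-shift) then gives the phenol without epoxidizing unactivated alkenes.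

Step 4
Reactants: 6 3,5-bis(methoxymethoxy)-4-farnesylphenol
Product: 7 2-iodo-3,5-bis(methoxymethoxy)-4-farnesylphenol
Conditions: I2 (1.0 equiv), NaHCO3, THF/H2O, 0 °C
Reagents that add atoms: iodine, II
Why: Electrophilic aromatic iodination of the phloroglucinol-type phenoxide, whose two free positions are equivalent and activated by three oxygens, should be much faster than any addition of iodine to the chain alkenes, and one equivalent of iodine should hold the reaction at the mono-iodide.

Step 5
Reactants: 8 methyl 3,5-dihydroxybenzoate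
Product: 9 methyl 3,5-bis(methoxymethoxy)benzoate
Conditions: NaH, MOMCl, DMF, 0 °C to rt
Reagents that add atoms: chloromethyl methyl ether (MOMCl), COCCl
Why: Williamson ether synthesis on the bis-phenoxide, which is formed without touching the non-enolizable methyl ester at 0 °C.

Step 6
Reactants: 9 methyl 3,5-bis(methoxymethoxy)benzoate; 10 N-methoxy-N-methylacetamide
Product: 11 3-[3,5-bis(methoxymethoxy)phenyl]-N-methoxy-N-methyl-3-oxopropanamide
Conditions: 10 (2 equiv), LiN(i-Pr)2 (2 equiv), THF, −78 °C; then 9, −78 to 0 °C; AcOH quench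
Reagents that add atoms: none
Why: Crossed Claisen condensation: the lithium enolate of the acetamide acylates the non-enolizable benzoate, and the second equivalent of enolate deprotonates the β-keto amide so that it is not attacked further.

Step 7
Reactants: 11 3-[3,5-bis(methoxymethoxy)phenyl]-N-methoxy-N-methyl-3-oxopropanamide
Product: 12 (3R)-3-[3,5-bis(methoxymethoxy)phenyl]-3-hydroxy-N-methoxy-N-methylpropanamide
Conditions: RuCl(p-cymene)[(R,R)-TsDPEN] (1 mol%), HCO2H/Et3N (5:2), DMF, 40 °C
Reagents that add atoms: none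
Why: Noyori-type asymmetric transfer hydrogenation of an aryl ketone: the chiral Ru hydride/NH pair delivers hydride to one face through the six-membered outer-sphere transition state ordered by the arene/CH contact, so the (R,R) catalyst should set the new carbinol center as R, as with aryl methyl ketones and β-keto esters or amides.

Step 8
Reactants: 7 2-iodo-3,5-bis(methoxymethoxy)-4-farnesylphenol; 12 (3R)-3-[3,5-bis(methoxymethoxy)phenyl]-3-hydroxy-N-methoxy-N-methylpropanamide
Product: 13 (3S)-3-[3,5-bis(methoxymethoxy)phenyl]-3-[2-iodo-3,5-bis(methoxymethoxy)-4-farnesylphenoxy]-N-methoxy-N-methylpropanamide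
Conditions: PPh3, DIAD, toluene, 0 °C to rt
Reagents that add atoms: none
Why: Mitsunobu reaction: the ortho-iodophenol (acidified by iodine) displaces the oxyphosphonium group by SN2, so the R carbinol becomes the S ether; the two meta oxygens of ring B disfavor ionization of the benzylic center and the amide is a weaker carbon acid than an ester, which should limit elimination to the cinnamamide.

Step 9
Reactants: 13 (3S)-3-[3,5-bis(methoxymethoxy)phenyl]-3-[2-iodo-3,5-bis(methoxymethoxy)-4-farnesylphenoxy]-N-methoxy-N-methylpropanamide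
Product: 16 (2S)-2-[3,5-bis(methoxymethoxy)phenyl]-5,7-bis(methoxymethoxy)-6-farnesylchroman-4-one, via aryllithium 14 (not isolated), via lithium hemiaminal alkoxide 15 (not isolated)
Conditions: t-BuLi (2.1 equiv), THF, −78 °C; then AcOH, −78 °C to rt
Reagents that add atoms: none
Why: Iodine–lithium exchange at C4a, which at −78 °C should be faster than deprotonation at C3 or addition of t-BuLi to the amide, gives aryllithium 14, held between O1 and the C5 OMOM oxygen; it adds to the Weinreb amide carbonyl to give the N-methoxy-chelated tetrahedral lithium alkoxide 15, which persists until the cold AcOH quench and then collapses to the C4 ketone of 16. The closest known reaction type is the Parham cyclization in its cycloacylation form with Weinreb amides, used for indanones, tetralones and chroman-4-ones. Ring C is closed by an anionic 6-exo-trig attack that forms the C4–C4a bond. No new stereocenter arises: C2 keeps the S configuration set in step 8, because the ketone stays masked as 15 in the basic medium, so that neither an enolate nor a retro-oxa-Michael opening is possible, and the quench is acidic. The step needs regioselectivity (6- against 8-farnesyl) and chemoselectivity: the first is secured by the local twofold axis of ring A through C6 and C8a, which made the two carbons ortho to O1 equivalent before iodination so that only the 6-farnesyl flavanone can form, and the second by the iodide, whose exchange should outrun the proton transfers that would expel the aryloxide by E1cB.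

Step 10
Reactants: 16 (2S)-2-[3,5-bis(methoxymethoxy)phenyl]-5,7-bis(methoxymethoxy)-6-farnesylchroman-4-one
Product: 17 (2S)-2-(3,5-dihydroxyphenyl)-5,7-dihydroxy-6-farnesylchroman-4-one
Conditions: 3 M aq. HCl, MeOH, 40 °C
Reagents that add atoms: none
Why: Acid-catalysed acetal exchange (MOM cleavage) with methanol as acceptor; dilute acid at mild temperature is the standard way to unmask MOM-protected prenylated flavanones and should spare the chain alkenes and the C2 center, which is labile to base but not to dilute acid.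

**Compound list**

1 | resorcinol | Oc1cccc(O)c1 | starting material
2 | 1,3-bis(methoxymethoxy)benzene | COCOc1cccc(OCOC)c1 | intermediate
3 | (2E,6E)-farnesyl bromide | CC(C)=CCC/C(C)=C/CC/C(C)=C/CBr | starting material
4 | 2-farnesyl-1,3-bis(methoxymethoxy)benzene | CC(C)=CCC/C(C)=C/CC/C(C)=C/Cc1c(OCOC)cccc1OCOC | intermediate
5 | 2-[3,5-bis(methoxymethoxy)-4-farnesylphenyl]-4,4,5,5-tetramethyl-1,3,2-dioxaborolane | CC(C)=CCC/C(C)=C/CC/C(C)=C/Cc1c(OCOC)cc(B2OC(C)(C)C(C)(C)O2)cc1OCOC | intermediate
6 | 3,5-bis(methoxymethoxy)-4-farnesylphenol | CC(C)=CCC/C(C)=C/CC/C(C)=C/Cc1c(OCOC)cc(O)cc1OCOC | intermediate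
7 | 2-iodo-3,5-bis(methoxymethoxy)-4-farnesylphenol | CC(C)=CCC/C(C)=C/CC/C(C)=C/Cc1c(OCOC)cc(O)c(I)c1OCOC | intermediate
8 | methyl 3,5-dihydroxybenzoate | COC(=O)c1cc(O)cc(O)c1 | starting material
9 | methyl 3,5-bis(methoxymethoxy)benzoate | COC(=O)c1cc(OCOC)cc(OCOC)c1 | intermediate
10 | N-methoxy-N-methylacetamide | CON(C)C(C)=O | starting material
11 | 3-[3,5-bis(methoxymethoxy)phenyl]-N-methoxy-N-methyl-3-oxopropanamide | CON(C)C(=O)CC(=O)c1cc(OCOC)cc(OCOC)c1 | intermediate
12 | (3R)-3-[3,5-bis(methoxymethoxy)phenyl]-3-hydroxy-N-methoxy-N-methylpropanamide | CON(C)C(=O)C[C@@H](O)c1cc(OCOC)cc(OCOC)c1 | intermediate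
13 | (3S)-3-[3,5-bis(methoxymethoxy)phenyl]-3-[2-iodo-3,5-bis(methoxymethoxy)-4-farnesylphenoxy]-N-methoxy-N-methylpropanamide | CC(C)=CCC/C(C)=C/CC/C(C)=C/Cc1c(OCOC)cc(O[C@@H](CC(=O)N(C)OC)c2cc(OCOC)cc(OCOC)c2)c(I)c1OCOC | intermediate
14 | aryllithium from 13 (lithium in place of iodine at C4a) | CC(C)=CCC/C(C)=C/CC/C(C)=C/Cc1c(OCOC)cc(O[C@@H](CC(=O)N(C)OC)c2cc(OCOC)cc(OCOC)c2)c([Li])c1OCOC | intermediate
15 | lithium alkoxide of the cyclic C4 N-methoxy-N-methyl hemiaminal (tetrahedral adduct; C4 configuration not defined) | CC(C)=CCC/C(C)=C/CC/C(C)=C/Cc1c(OCOC)cc2c(c1OCOC)C(O[Li])(N(C)OC)C[C@@H](c1cc(OCOC)cc(OCOC)c1)O2 | intermediate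
16 | (2S)-2-[3,5-bis(methoxymethoxy)phenyl]-5,7-bis(methoxymethoxy)-6-farnesylchroman-4-one | CC(C)=CCC/C(C)=C/CC/C(C)=C/Cc1c(OCOC)cc2c(c1OCOC)C(=O)C[C@@H](c1cc(OCOC)cc(OCOC)c1)O2 | intermediate
17 | (2S)-2-(3,5-dihydroxyphenyl)-5,7-dihydroxy-6-[(2E,6E)-3,7,11-trimethyldodeca-2,6,10-trien-1-yl]-2,3-dihydro-4H-chromen-4-one | CC(C)=CCC/C(C)=C/CC/C(C)=C/Cc1c(O)cc2c(c1O)C(=O)C[C@@H](c1cc(O)cc(O)c1)O2 | target

**Count and risks**

Total steps: 10. Longest linear sequence: 7 steps (steps 1, 2, 3, 4, 8, 9, 10); the ring B branch (steps 5, 6, 7) joins at step 8.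

The three steps most likely to fail:

Step 8. The activated benzylic oxyphosphonium may eliminate to the cinnamamide, the hindered ortho-iodophenol may attack slowly, or partial ionization may erode the configuration. The fallback sets out from 7 and 12 and returns at 16; it makes the C-acyl bond first and closes ring C at O1–C2 instead. Compound 12 is silylated (TBSCl, imidazole, DMF) to (3R)-3-[3,5-bis(methoxymethoxy)phenyl]-3-(tert-butyldimethylsilyloxy)-N-methoxy-N-methylpropanamide F5. Compound 7 is converted with NaH and then t-BuLi (THF, −78 °C) into its O,C-dianion, which is acylated by F5 to the 2-hydroxyaryl β-silyloxy ketone F6. HF·pyridine (THF, 0 °C) gives the (R)-β-hydroxy ketone F7, and an intramolecular Mitsunobu reaction (PPh3, DIAD, THF, 0 °C; 6-exo-tet, inversion) gives 16. The only free phenol of F7 is the one on the symmetry axis, so the regiochemistry stays fixed.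

Step 9. t-BuLi may deprotonate C3 and so expel the aryloxide by E1cB, may add to the amide, or the aryllithium may be protonated before it closes the ring. The fallback sets out from 13 and returns at 16; it makes the same C4–C4a bond under neutral conditions by a Nozaki–Hiyama–Kishi reaction. i-Bu2AlH (THF, −78 °C) reduces the Weinreb amide of 13 to (3S)-3-[3,5-bis(methoxymethoxy)phenyl]-3-[2-iodo-3,5-bis(methoxymethoxy)-4-farnesylphenoxy]propanal F8. CrCl2 with catalytic NiCl2 (DMF, rt) adds the aryl iodide to the aldehyde to give the flavan-4-ol (2S)-2-[3,5-bis(methoxymethoxy)phenyl]-5,7-bis(methoxymethoxy)-6-farnesylchroman-4-ol F9 as a mixture of C4 epimers. Dess–Martin periodinane (NaHCO3, CH2Cl2, 0 °C) oxidizes F9 to 16.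

Step 3. The catalyst may hydroborate or borylate the chain alkenes, or the alkenes may slow the arene borylation. The fallback sets out from 2 and returns at 6; it introduces the oxygen before the chain. Compound 2 is borylated under the same iridium catalysis at C5 to 2-[3,5-bis(methoxymethoxy)phenyl]-4,4,5,5-tetramethyl-1,3,2-dioxaborolane F1 and oxidized (NaOH, H2O2) to 3,5-bis(methoxymethoxy)phenol F2. TIPSCl/imidazole (DMF) gives [3,5-bis(methoxymethoxy)phenoxy]triisopropylsilane F3. n-BuLi, then CuBr·SMe2 (10 mol%) and 3, farnesylate the position between the two OMOM groups (the bulky, non-coordinating silyloxy group does not direct) to give [3,5-bis(methoxymethoxy)-4-farnesylphenoxy]triisopropylsilane F4. Bu4NF (THF, 0 °C) gives 6.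

**Further compounds**

F1 | step 3 | 2-[3,5-bis(methoxymethoxy)phenyl]-4,4,5,5-tetramethyl-1,3,2-dioxaborolane | COCOc1cc(OCOC)cc(B2OC(C)(C)C(C)(C)O2)c1
F2 | step 3 | 3,5-bis(methoxymethoxy)phenol | COCOc1cc(O)cc(OCOC)c1
F3 | step 3 | [3,5-bis(methoxymethoxy)phenoxy]triisopropylsilane | COCOc1cc(OCOC)cc(O[Si](C(C)C)(C(C)C)C(C)C)c1
F4 | step 3 | [3,5-bis(methoxymethoxy)-4-farnesylphenoxy]triisopropylsilane | CC(C)=CCC/C(C)=C/CC/C(C)=C/Cc1c(OCOC)cc(O[Si](C(C)C)(C(C)C)C(C)C)cc1OCOC
F5 | step 8 | (3R)-3-[3,5-bis(methoxymethoxy)phenyl]-3-(tert-butyldimethylsilyloxy)-N-methoxy-N-methylpropanamide | CON(C)C(=O)C[C@@H](O[Si](C)(C)C(C)(C)C)c1cc(OCOC)cc(OCOC)c1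
F6 | step 8 | (3R)-3-[3,5-bis(methoxymethoxy)phenyl]-3-(tert-butyldimethylsilyloxy)-1-[2-hydroxy-4,6-bis(methoxymethoxy)-5-farnesylphenyl]propan-1-one | CC(C)=CCC/C(C)=C/CC/C(C)=C/Cc1c(OCOC)cc(O)c(C(=O)C[C@@H](O[Si](C)(C)C(C)(C)C)c2cc(OCOC)cc(OCOC)c2)c1OCOC
F7 | step 8 | (3R)-3-[3,5-bis(methoxymethoxy)phenyl]-3-hydroxy-1-[2-hydroxy-4,6-bis(methoxymethoxy)-5-farnesylphenyl]propan-1-one | CC(C)=CCC/C(C)=C/CC/C(C)=C/Cc1c(OCOC)cc(O)c(C(=O)C[C@@H](O)c2cc(OCOC)cc(OCOC)c2)c1OCOC
F8 | step 9 | (3S)-3-[3,5-bis(methoxymethoxy)phenyl]-3-[2-iodo-3,5-bis(methoxymethoxy)-4-farnesylphenoxy]propanal | CC(C)=CCC/C(C)=C/CC/C(C)=C/Cc1c(OCOC)cc(O[C@@H](CC=O)c2cc(OCOC)cc(OCOC)c2)c(I)c1OCOC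
F9 | step 9 | (2S)-2-[3,5-bis(methoxymethoxy)phenyl]-5,7-bis(methoxymethoxy)-6-farnesylchroman-4-ol (C4 epimers) | CC(C)=CCC/C(C)=C/CC/C(C)=C/Cc1c(OCOC)cc2c(c1OCOC)C(O)C[C@@H](c1cc(OCOC)cc(OCOC)c1)O2
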